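**Retrosynthetic overview**
- Nymphaeol A comes from its tetrakis(TBS) ether by one buffered fluoride deprotection (TBS = tert-butyldimethylsilyl).
- The strategy rests on C2 of ring C: in the open precursor it is the benzylic CH2 of the O1 aryl benzyl ether, whose two enantiotopic hydrogens lie 1,6 to C3 (C3–C4–C4a–C8a–O1–C2). A rhodium carbenoid at C3 inserts into one of them, forming C2–C3 and closing ring C.
- The diazoketone comes from the corresponding methyl ketone by detrifluoroacetylative diazo transfer, so no aldehyde oxidation, acid chloride or diazomethane is needed.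
- The methyl ketone comes from 3-geranyl-2,4,6-trihydroxyacetophenone by O4 silylation, Mitsunobu etherification of O6 (para to geranyl) with 3,4-bis(TBSO)benzyl alcohol, and O2 silylation; the geranyl group is put on by C-alkylation of 2,4,6-trihydroxyacetophenone.
- Rings A and B are bought; ring C is the only ring formed.

Key step: step 8

Assumption: the sense of induction of the tert-leucinate-derived dirhodium catalyst on this substrate cannot be predicted with confidence. A test cyclisation settles which enantiomer of Rh2(PTTL)4 is to be used.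

**Step 1**
Reactants: 1 2,4,6-trihydroxyacetophenone; 2 geranyl bromide
Product: 3 1-(3-geranyl-2,4,6-trihydroxyphenyl)ethanone
Conditions: DBU (1.1 equiv), THF, 0 °C to rt; 1 in slight excess
Reagents that add atoms: none
Why: C-alkylation of the ambident phloroacetophenone anion by SN2 attack on the primary allylic bromide should place geranyl at C3 with the E alkene intact; the ring is symmetric so only one C-monoalkyl product exists, and excess ketone limits O-alkyl and dialkyl by-products.

**Step 2**
Reactants: 3 1-(3-geranyl-2,4,6-trihydroxyphenyl)ethanone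
Product: 4 1-[4-(TBSO)-3-geranyl-2,6-dihydroxyphenyl]ethanone
Conditions: TBSCl (1.05 equiv), imidazole, CH2Cl2–DMF, –20 to 0 °C
Reagents that add atoms: tert-butyldimethylsilyl chloride, CC(C)(C)[Si](C)(C)Cl
Why: Selective phenol silylation: the para hydroxyl (O4) is the most acidic and the only one that neither chelates nor flanks the acetyl group, so one equivalent of silyl chloride should take it first.

**Step 3**
Reactants: 5 3,4-dihydroxybenzaldehyde
Product: 6 3,4-bis(TBSO)benzaldehyde
Conditions: TBSCl (2.3 equiv), imidazole, DMF, rt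
Reagents that add atoms: tert-butyldimethylsilyl chloride, CC(C)(C)[Si](C)(C)Cl
Why: Standard imidazole-promoted silylation of both catechol hydroxyls.

**Step 4**
Reactants: 6 3,4-bis(TBSO)benzaldehyde
Product: 7 3,4-bis(TBSO)benzyl alcohol
Conditions: NaBH4, THF–MeOH, 0 °C
Reagents that add atoms: none
Why: Borohydride reduction of an aryl aldehyde to the benzylic alcohol; short reaction at 0 °C spares the aryl silyl ethers.

**Step 5**
Reactants: 4 1-[4-(TBSO)-3-geranyl-2,6-dihydroxyphenyl]ethanone; 7 3,4-bis(TBSO)benzyl alcohol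
Product: 8 1-{6-[3,4-bis(TBSO)benzyloxy]-4-(TBSO)-3-geranyl-2-hydroxyphenyl}ethanone
Conditions: PPh3, DIAD, THF, 0 °C to rt
Reagents that add atoms: none
Why: Mitsunobu etherification under neutral conditions: the O2 hydroxyl is pressed into the hydrogen bond to the acetyl oxygen by the neighbouring geranyl group and is flanked on both sides, so the unhindered O6 phenol (para to geranyl) should be the one alkylated by the activated primary benzylic alcohol.

**Step 6**
Reactants: 8 1-{6-[3,4-bis(TBSO)benzyloxy]-4-(TBSO)-3-geranyl-2-hydroxyphenyl}ethanone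
Product: 9 1-{6-[3,4-bis(TBSO)benzyloxy]-2,4-bis(TBSO)-3-geranylphenyl}ethanone
Conditions: TBSOTf (1.3 equiv), 2,6-lutidine, CH2Cl2, –78 to 0 °C
Reagents that add atoms: tert-butyldimethylsilyl trifluoromethanesulfonate, CC(C)(C)[Si](C)(C)OS(=O)(=O)C(F)(F)F
Why: The silyl triflate is reactive enough to silylate the chelated, doubly flanked phenol, while 2,6-lutidine is too weak a base to turn the methyl ketone into its silyl enol ether.

**Step 7**
Reactants: 9 1-{6-[3,4-bis(TBSO)benzyloxy]-2,4-bis(TBSO)-3-geranylphenyl}ethanone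
Product: 11 2-diazo-1-{6-[3,4-bis(TBSO)benzyloxy]-2,4-bis(TBSO)-3-geranylphenyl}ethanone, via trifluoroacetyl diketone 10 (not isolated)
Conditions: LiN(SiMe3)2, THF, –78 °C; CF3CO2CH2CF3; dilute HCl wash; then MsN3, Et3N, H2O (1 equiv), MeCN, rt
Reagents that add atoms: methanesulfonyl azide, CS(=O)(=O)N=[N+]=[N-]; 2,2,2-trifluoroethyl trifluoroacetate, O=C(OCC(F)(F)F)C(F)(F)F (its atoms stay only in 10)
Why: Detrifluoroacetylative diazo transfer: the kinetic lithium enolate of the methyl ketone (the only enolisable site) is C-trifluoroacetylated, and the activated diketone accepts the diazo group from the sulfonyl azide with loss of the trifluoroacetyl group as its sulfonamide.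

**Step 8**
Reactants: 11 2-diazo-1-{6-[3,4-bis(TBSO)benzyloxy]-2,4-bis(TBSO)-3-geranylphenyl}ethanone
Product: 12 (2S)-6-geranyl-5,7,3',4'-tetrakis(TBSO)flavanone
Conditions: Rh2(PTTL)4 [dirhodium tetrakis(N-phthaloyl-tert-leucinate)] (2 mol %; the antipode that gives the (2S) series), CH2Cl2, 0 °C, slow addition of 11
Reagents that add atoms: none
Why: The dirhodium tetracarboxylate expels N2 from 11 to give an electrophilic rhodium carbenoid at C3, which inserts into one of the two enantiotopic benzylic C2–H bonds of the O1–CH2–aryl ether through a concerted, hydride-transfer-like three-centre transition state, forming C2–C3 and releasing the catalyst. The closest known reaction type is the intramolecular C–H insertion of ortho-alkoxyaryl diazoketones catalysed by chiral divalent rhodium carboxylates, which gives 2-substituted chroman-4-ones. Ring C (the pyranone) is closed by a 1,6-insertion, the six atoms C3–C4–C4a–C8a–O1–C2 becoming the ring as the C2–C3 bond forms. C2 is the only new stereocentre and is set by catalyst control, the phthalimido and tert-butyl groups of the ligand sphere deciding which enantiotopic hydrogen reaches the carbenoid, so the (2S) sense depends on the ligand antipode chosen. The step needs insertion to outrun oxonium-ylide formation at O1 with [1,2]-benzyl shift, attack at the O5 oxygen and alkene cyclopropanation: the C2–H bonds are doubly activated (α-oxygen, electron-rich aryl), the di-ortho-substituted ketone is twisted out of the ring plane and so resists the planar five-membered ylide, the bulky silyl group on O5 offers no activated C–H and shields that oxygen, and the geranyl alkenes sit meta to the acyl group and cannot reach the carbenoid without a strained bridge.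

**Step 9**
Reactants: 12 (2S)-6-geranyl-5,7,3',4'-tetrakis(TBSO)flavanone
Product: 13 nymphaeol A, (2S)-2-(3,4-dihydroxyphenyl)-6-[(2E)-3,7-dimethylocta-2,6-dien-1-yl]-5,7-dihydroxychroman-4-one
Conditions: HF·pyridine, pyridine, THF, 0 °C to rt, under argon; pH 7 buffer work-up
Reagents that add atoms: none
Why: Fluoride-driven cleavage of the four aryl silyl ethers under buffered, weakly acidic conditions; no free phenoxide is formed, so the retro-oxa-Michael ring opening that would racemise C2 is avoided, and the geranyl chain is not cyclised.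

**Compound list**
1 | 2,4,6-trihydroxyacetophenone | CC(=O)c1c(O)cc(O)cc1O | starting material
2 | geranyl bromide, (2E)-1-bromo-3,7-dimethylocta-2,6-diene | CC(C)=CCC/C(C)=C/CBr | starting material
3 | 1-(3-geranyl-2,4,6-trihydroxyphenyl)ethanone | CC(C)=CCC/C(C)=C/Cc1c(O)cc(O)c(C(C)=O)c1O | intermediate
4 | 1-[4-(tert-butyldimethylsilyloxy)-3-geranyl-2,6-dihydroxyphenyl]ethanone | CC(C)=CCC/C(C)=C/Cc1c(O[Si](C)(C)C(C)(C)C)cc(O)c(C(C)=O)c1O | intermediate
5 | 3,4-dihydroxybenzaldehyde | O=Cc1ccc(O)c(O)c1 | starting material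
6 | 3,4-bis(tert-butyldimethylsilyloxy)benzaldehyde | O=Cc1ccc(O[Si](C)(C)C(C)(C)C)c(O[Si](C)(C)C(C)(C)C)c1 | intermediate
7 | 3,4-bis(tert-butyldimethylsilyloxy)benzyl alcohol | OCc1ccc(O[Si](C)(C)C(C)(C)C)c(O[Si](C)(C)C(C)(C)C)c1 | intermediate
8 | 1-{6-[3,4-bis(tert-butyldimethylsilyloxy)benzyloxy]-4-(tert-butyldimethylsilyloxy)-3-geranyl-2-hydroxyphenyl}ethanone | CC(C)=CCC/C(C)=C/Cc1c(O[Si](C)(C)C(C)(C)C)cc(OCc2ccc(O[Si](C)(C)C(C)(C)C)c(O[Si](C)(C)C(C)(C)C)c2)c(C(C)=O)c1O | intermediate
9 | 1-{6-[3,4-bis(tert-butyldimethylsilyloxy)benzyloxy]-2,4-bis(tert-butyldimethylsilyloxy)-3-geranylphenyl}ethanone | CC(C)=CCC/C(C)=C/Cc1c(O[Si](C)(C)C(C)(C)C)cc(OCc2ccc(O[Si](C)(C)C(C)(C)C)c(O[Si](C)(C)C(C)(C)C)c2)c(C(C)=O)c1O[Si](C)(C)C(C)(C)C | intermediate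
10 | 4,4,4-trifluoro-1-{6-[3,4-bis(tert-butyldimethylsilyloxy)benzyloxy]-2,4-bis(tert-butyldimethylsilyloxy)-3-geranylphenyl}butane-1,3-dione | CC(C)=CCC/C(C)=C/Cc1c(O[Si](C)(C)C(C)(C)C)cc(OCc2ccc(O[Si](C)(C)C(C)(C)C)c(O[Si](C)(C)C(C)(C)C)c2)c(C(=O)CC(=O)C(F)(F)F)c1O[Si](C)(C)C(C)(C)C | intermediate
11 | 2-diazo-1-{6-[3,4-bis(tert-butyldimethylsilyloxy)benzyloxy]-2,4-bis(tert-butyldimethylsilyloxy)-3-geranylphenyl}ethanone | CC(C)=CCC/C(C)=C/Cc1c(O[Si](C)(C)C(C)(C)C)cc(OCc2ccc(O[Si](C)(C)C(C)(C)C)c(O[Si](C)(C)C(C)(C)C)c2)c(C(=O)C=[N+]=[N-])c1O[Si](C)(C)C(C)(C)C | intermediate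
12 | (2S)-6-geranyl-5,7,3',4'-tetrakis(tert-butyldimethylsilyloxy)flavanone | CC(C)=CCC/C(C)=C/Cc1c(O[Si](C)(C)C(C)(C)C)cc2c(c1O[Si](C)(C)C(C)(C)C)C(=O)C[C@@H](c1ccc(O[Si](C)(C)C(C)(C)C)c(O[Si](C)(C)C(C)(C)C)c1)O2 | intermediate
13 | nymphaeol A, (2S)-6-geranyl-5,7,3',4'-tetrahydroxyflavanone | CC(C)=CCC/C(C)=C/Cc1c(O)cc2c(c1O)C(=O)C[C@@H](c1ccc(O)c(O)c1)O2 | target

**Step count**
Total: 9 steps. Longest linear sequence: 7 steps (steps 1, 2, 5, 6, 7, 8, 9); steps 3 and 4 make the benzyl alcohol side arm.

**Steps most likely to fail**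

1. Step 8. The carbenoid may be trapped by the O1 lone pair, with the resulting oxonium ylide undergoing a [1,2]-benzyl shift to a benzofuranone, or the catalyst may discriminate poorly between the two enantiotopic hydrogens.
Fallback, from 4 back to 12, making ring C by C–O bond formation at a preset carbinol:
   - Mitsunobu reaction of 4 with allyl alcohol (PPh3, DIAD), with the same O6 selectivity as step 5, should give 1-[6-(allyloxy)-4-(TBSO)-3-geranyl-2-hydroxyphenyl]ethanone F1.
   - TBSOTf and 2,6-lutidine should give the O2 silyl ether 1-[6-(allyloxy)-2,4-bis(TBSO)-3-geranylphenyl]ethanone F2.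
   - A boron-mediated asymmetric aldol addition of F2 to aldehyde 6 follows (B-chlorodiisopinocampheylborane of the antipode that delivers the (R)-carbinol, Et3N, –78 °C, diethanolamine work-up). It should give (3R)-1-[6-(allyloxy)-2,4-bis(TBSO)-3-geranylphenyl]-3-[3,4-bis(TBSO)phenyl]-3-hydroxypropan-1-one F3.
   - Deallylation with Pd(PPh3)4 (zerovalent palladium) and morpholine should free the O6 phenol, giving (3R)-1-[2,4-bis(TBSO)-3-geranyl-6-hydroxyphenyl]-3-[3,4-bis(TBSO)phenyl]-3-hydroxypropan-1-one F4.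
   - Intramolecular Mitsunobu etherification of F4 (PPh3, DIAD) should close ring C with inversion at the benzylic carbon to give 12. Any shortfall in enantiomeric purity from the aldol step would be made up by chromatography on a chiral phase.

2. Step 2. The silyl chloride may fail to distinguish the O4 and O6 hydroxyls, or may silylate twice, which scrambles the later placement of the benzyl ether.
Fallback, from 1 back to 9, fixing the oxygen pattern by rearrangement instead of by selective protection:
   - Bis-silylation of 1 (TBSCl 2.1 equiv, imidazole) leaves one chelated hydroxyl and should give 1-[2-hydroxy-4,6-bis(TBSO)phenyl]ethanone F5.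
   - Mitsunobu reaction of F5 with geraniol should give the O-geranyl ether 1-[2-(geranyloxy)-4,6-bis(TBSO)phenyl]ethanone F6.
   - Heating F6 in N,N-diethylaniline at about 190 °C should bring about the tandem Claisen–Cope (para-Claisen) rearrangement. This moves geranyl to the carbon para to the ether oxygen, between the two silyloxy groups, and should give 1-[3-geranyl-6-hydroxy-2,4-bis(TBSO)phenyl]ethanone F7, whose only free hydroxyl is the one para to geranyl.
   - Mitsunobu reaction of F7 with 7 should give 9. The E geometry of the geranyl alkene would have to be checked after the rearrangement.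

3. Step 7. The lithium enolate may pull the neighbouring O2 silyl group onto its own oxygen, or the aqueous amine of the transfer stage may strip an aryl silyl ether.
Fallback, from 9 back to 11, with no enolate and no aqueous base:
   - Condensation of 9 with tert-butoxybis(dimethylamino)methane (toluene, 60–80 °C) should give the enaminone (2E)-3-(dimethylamino)-1-{6-[3,4-bis(TBSO)benzyloxy]-2,4-bis(TBSO)-3-geranylphenyl}prop-2-en-1-one F8.
   - Treatment of F8 with methanesulfonyl azide in MeCN at rt should give 11 by cycloaddition and fragmentation of the triazoline, the aminomethylene carbon leaving as the N-sulfonyl formamidine.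

**Further compounds**
F1 | step 8 | 1-[6-(allyloxy)-4-(tert-butyldimethylsilyloxy)-3-geranyl-2-hydroxyphenyl]ethanone | CC(C)=CCC/C(C)=C/Cc1c(O[Si](C)(C)C(C)(C)C)cc(OCC=C)c(C(C)=O)c1O
F2 | step 8 | 1-[6-(allyloxy)-2,4-bis(tert-butyldimethylsilyloxy)-3-geranylphenyl]ethanone | CC(C)=CCC/C(C)=C/Cc1c(O[Si](C)(C)C(C)(C)C)cc(OCC=C)c(C(C)=O)c1O[Si](C)(C)C(C)(C)C
F3 | step 8 | (3R)-1-[6-(allyloxy)-2,4-bis(tert-butyldimethylsilyloxy)-3-geranylphenyl]-3-[3,4-bis(tert-butyldimethylsilyloxy)phenyl]-3-hydroxypropan-1-one | CC(C)=CCC/C(C)=C/Cc1c(O[Si](C)(C)C(C)(C)C)cc(OCC=C)c(C(=O)C[C@@H](O)c2ccc(O[Si](C)(C)C(C)(C)C)c(O[Si](C)(C)C(C)(C)C)c2)c1O[Si](C)(C)C(C)(C)C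
F4 | step 8 | (3R)-1-[2,4-bis(tert-butyldimethylsilyloxy)-3-geranyl-6-hydroxyphenyl]-3-[3,4-bis(tert-butyldimethylsilyloxy)phenyl]-3-hydroxypropan-1-one | CC(C)=CCC/C(C)=C/Cc1c(O[Si](C)(C)C(C)(C)C)cc(O)c(C(=O)C[C@@H](O)c2ccc(O[Si](C)(C)C(C)(C)C)c(O[Si](C)(C)C(C)(C)C)c2)c1O[Si](C)(C)C(C)(C)C
F5 | step 2 | 1-[2-hydroxy-4,6-bis(tert-butyldimethylsilyloxy)phenyl]ethanone | CC(=O)c1c(O)cc(O[Si](C)(C)C(C)(C)C)cc1O[Si](C)(C)C(C)(C)C
F6 | step 2 | 1-[2-(geranyloxy)-4,6-bis(tert-butyldimethylsilyloxy)phenyl]ethanone | CC(C)=CCC/C(C)=C/COc1cc(O[Si](C)(C)C(C)(C)C)cc(O[Si](C)(C)C(C)(C)C)c1C(C)=O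
F7 | step 2 | 1-[3-geranyl-6-hydroxy-2,4-bis(tert-butyldimethylsilyloxy)phenyl]ethanone | CC(C)=CCC/C(C)=C/Cc1c(O[Si](C)(C)C(C)(C)C)cc(O)c(C(C)=O)c1O[Si](C)(C)C(C)(C)C
F8 | step 7 | (2E)-3-(dimethylamino)-1-{6-[3,4-bis(tert-butyldimethylsilyloxy)benzyloxy]-2,4-bis(tert-butyldimethylsilyloxy)-3-geranylphenyl}prop-2-en-1-one | CC(C)=CCC/C(C)=C/Cc1c(O[Si](C)(C)C(C)(C)C)cc(OCc2ccc(O[Si](C)(C)C(C)(C)C)c(O[Si](C)(C)C(C)(C)C)c2)c(C(=O)/C=C/N(C)C)c1O[Si](C)(C)C(C)(C)C
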